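Sunday's flask held 2.62 times the reagent of Friday's, all else equal, yet at 20.0 min its side product reads 57.6% against Friday's 64.7%, while target reads 31.3% against 20.7%. How can so large a change in reagent move the side product so little?

in all of them: substrate 19 mM; free catalyst 9.5 µM; second catalyst 3.8 mM

| charge | reagent | remark | time |
|---|---|---|---|
| Friday's | 13 mM | run made earlier |  |
| Sunday's | 34 mM | run made earlier |  |
| teal | 18.0 mM |  | 25 min |
| blue | 24.0 mM |  | 25 min |
| red | 31.0 mM |  | 25 min |

| run | time / min | target / % | open intermediate / % | side product / % | substrate / % |
|---|---|---|---|---|---|
| Friday's | 2.00 | 4.0 | 72.5 | 8.4 | 14.8 |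
| Friday's | 6.00 | 13.3 | 55.4 | 31.2 | 0 |
| Friday's | 12.0 | 18.1 | 29.5 | 51.1 | 0.5 |
| Friday's | 20.0 | 20.7 | 13.2 | 64.7 | 0.2 |
| Sunday's | 1.33 | 3.8 | 63.7 | 3.7 | 27.3 |
| Sunday's | 3.00 | 11.8 | 68.7 | 14.8 | 4.9 |
| Sunday's | 8.00 | 24.6 | 38.3 | 36.3 | 0 |
| Sunday's | 20.0 | 31.3 | 10.5 | 57.6 | 0.4 |

(each reading ± 0.5 percentage points)

- which of these there is most of at the end, counted by the substrate in it, teal (substrate / target / side product / open intermediate)
- which of these there is most of at the end, counted by the substrate in it, blue (substrate / target / side product / open intermediate)
- which of these there is most of at the end, counted by the substrate in it, red (substrate / target / side product / open intermediate)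
- the largest of these amounts at the end, in percent of the substrate charged, teal
- the largest of these amounts at the end, in percent of the substrate charged, blue
- the largest of these amounts at the end, in percent of the substrate charged, red

- the numbers in the tables scatter by 0.5 percentage points (one standard deviation)

I count lifetimes. The substrate reads 0.5% at 12.0 min on Friday and 0% at 8.00 min on Sunday, so from those readings on, the open intermediate is simply emptying. I define the side-step lifetime as the area under the open-intermediate curve divided by the side product gained, taking the area from the logarithmic mean of two readings. Friday gives 11.9 min and Sunday 12.1 min. So between these two charges of reagent this lifetime does not move beyond the scatter of the readings, and I carry 12.0 min.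

The open intermediate's whole fall has lifetimes of 9.95 min on Friday and 9.27 min on Sunday. Running both forward to 25 min gives side product of 69.0% and 61.0%. Interpolating in reagent, my own figures are 67.1% for teal, 64.8% for blue and 62.1% for red. Even red leaves 37.9% for everything else, so side product leads in each.

The forecast says “More reagent therefore gives more target, but side product still wins.” It gives 67%, 64.5% and 62%, a little below mine for blue.

The flasks give side product at 67.1%, 64.3% and 62.1%.

    second catalyst → spent catalyst (k = 0.00142 s⁻¹)
    substrate + free catalyst → free catalyst + open intermediate (k = 1710 M⁻¹ s⁻¹)
    second catalyst + open intermediate ⇌ catalyst intermediate (K = 0.228 M⁻¹, k = 0.554 M⁻¹ s⁻¹)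
    reagent + catalyst intermediate → second catalyst + target (k = 127 M⁻¹ s⁻¹)
    open intermediate → side product (k = 0.00140 s⁻¹)

In red, target creeps from 28.4% at 12.5 min to 31.2% at 25.0 min, though reagent stands at 80.9% of its charge at that end. The wearing away of reagent is not the reason: holding reagent at its charge gives 61.3% side product in red instead of 62.1%. The back reaction of catalyst intermediate and the conversion of second catalyst into spent catalyst act together: removing the first gives 50.6%, removing the second 52.1%. Over that stretch 12.0 min predicts a red gain of 14 percentage points; red gains 14 points. Reckoned backward from blue's 49.5% at 12.5 min, the lifetime puts blue at 6.0 min at 29.8%; the simulation gives 29.8%.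

The earlier runs and the new flask were computed for an exercise; scatter was added.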